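# Total synthesis plan for CNP0182155.1 via a temporary Prins dioxane

Abbreviation used throughout: TBS = tert-butyldimethylsilyl. Atom labels O1, C2–C7 refer to the target (oxane ring O1, C2–C6; exocyclic carbinol carbon C7).

## The problem

The target is a single oxane ring (O1, C2–C6) carrying a 4-hydroxyphenyl group on C2, an (E)-3-(4-hydroxyphenyl)allyl chain on C3 and, on C5, an exocyclic carbinol carbon C7 with a third 4-hydroxyphenyl group. Nothing is fused or bridged, so the work lies in an open C2–C3–C4–C5(–C6)–C7 chain with four stereocentres and in one C–O ring closure. The three ring substituents are all cis (2R,3S,5R), so with the C3 and C5 groups equatorial the C2 aryl group stands axial; the target is therefore not the more stable C2 epimer, and C2 has to be fixed before ring closure and must not ionise afterwards. C2/C3 are neighbours and can be set in one aldol-type event, and so can C5/C7, but the two pairs are separated by the C4 methylene group and cannot be trusted to control each other. Both benzylic C–O bonds (C2–O1 and C7–OH) stand para to a phenol oxygen: acid opens them through quinone-methide-like cations, and base does the same once a free phenoxide faces a benzylic leaving group. The E alkene of the side chain excludes hydrogenation and must be told apart from any other alkene used on the way. The enabling feature is the C6–C5–C7–O unit: C5 carries the ring methylene C6 and C7 carries oxygen, which is the carbon and oxygen of formaldehyde added to one face of an (E)-C5=C7 styrene double bond, and the C4–C5=C7–aryl unit so revealed is a second cinnamyl group on C3.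

## Retrosynthesis

**O1–C6 (ring opening).** The oxane of 25 is cut at O1–C6, giving the open-chain hydroxy tosylate 23 (phenols as acetates), then its silyl ether 22 and the diol 21. The neighbouring cut, O1–C2, would close the ring at a benzylic carbon through a cation or quinone methide and leave C2 to thermodynamic control, that is, to the equatorial aryl epimer. Closure at the primary C6 leaves the C2–O bond untouched. The precursor has no ring. The forward step must be a 6-exo-tet displacement by the C2 alkoxide, run together with loss of the phenol acetates (through triphenol 24). This is only safe if O2 is a free hydroxyl, not an ester, when the phenoxides appear; hence the silyl ether on O2 in 22, removed under non-basic conditions before base is admitted.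

**Side-chain C=C (cross-metathesis).** The alkene of the C3 side chain of 21 is cut, giving the allyl-bearing diol 19 and 4-acetoxystyrene 20. Carrying the cinnamyl group as allyl keeps the two three-carbon arms on C3 different during the key step; an earlier arene would put two styrenes into the molecule. 19 is smaller by one arene. The forward reaction only has to deliver the E isomer beside two free hydroxyls.

**C6–O/C7–O as a formal.** The two hydroxyls of 19 are tied back into the methylene acetal of the trans-4,5-disubstituted 1,3-dioxane 17. This adds one carbon that the target does not contain, the price of the next cut. The forward step must remove a formaldehyde acetal without ionising the benzylic C7–O bond or touching the silyl ether and esters.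

**C5–C6 and C7–O (Prins, key cut).** In 17 the bonds C5–C6 and C7–O are cut together with the acetal C–O bonds, returning the (E)-styrene 15 and two molecules of formaldehyde 16. The competing cut at C5–C7 (an anti-aldol) would need a carboxyl group at C6, a two-carbon chain extension, an auxiliary and a hydride reduction. The Prins cut takes the alkene as a cross-coupling delivers it and builds both bonds and the C7 oxygen in one catalytic operation. Two stereocentres and the 1,3-dioxygen pattern disappear; 15 keeps only C2 and C3. The forward reaction must put carbon on C5 with the charge at benzylic C7, add suprafacially so that E becomes trans, let the catalyst rather than the C3 centre choose the alkene face, and ignore the allyl group. For this step both arenes are acetates, which hold them near the electronic level of styrene, and O2 is silylated so that it cannot form its own oxocarbenium ion with formaldehyde.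

**C4–C5 (sp3–sp2 coupling) and protecting-group exchange.** 15 is taken back, by exchange of one aryl silyl ether for an acetate, to 13. 13 is cut at C4–C5 into the primary iodide 9 (as its zinc reagent 12) and the (E)-vinyl iodide 11, one olefination away from 4-acetoxybenzaldehyde 10. An olefination across C5=C7 was the neighbour; it would need a homologation of 9 and would have to fight for E selectivity, whereas the coupling transfers the geometry of 11 unchanged. The cut removes one arene and leaves a fragment with two stereocentres. The forward step needs a primary alkylzinc without a β-leaving group.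

**C2–C3 (aldol).** Iodide 9 comes from alcohol 8, 8 from imide 7 by reductive loss of the auxiliary, and 7 from aldol adduct 6. 6 is cut at C2–C3 into pentenoyl imide 3 and the silyl-protected aldehyde 4; 3 is the acylation product of oxazolidinone 1 with acid chloride 2. With the imide carbonyl (the later C4) in the chain, the allyl group on C3 and the oxygen on C2 are syn, the Evans syn-aldol pattern, and the (R)-auxiliary gives the required enantiomer. The phenol is a silyl ether here because it must pass the oxidative aldol work-up and the hydride reduction, which an aryl acetate would not.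

## Roads not taken

Alternative 1: The cut is made twice at once, at C2–C3 and C5–C7, on a symmetric five-carbon diacid. Both imides of the glutaryl bis-imide A1 are enolised under mild conditions (MgCl2, an amine, a chlorosilane), and each enolate adds to one molecule of aldehyde 4, giving the bis(anti-aldol) A2.
- Merits: all four stereocentres arise in one flask under auxiliary control. The two halves of A2 are homotopic, so activation of either primary carbon after reduction leads to the same oxane. Every reaction is of a known type. In stereocentres per step and in freedom from untested chemistry this road is better than the chosen one.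
- Weak points: the magnesium-catalysed anti-aldol wants an electrophilic aromatic aldehyde, and 4 with its para silyloxy group is a poor one. The second addition, next to an already branched aldolate, may stall or revert. Afterwards the two carboxyl carbons must part ways, one to C6 and one to the first carbon of the cinnamyl chain. That means two reductions, a statistical mono-activation and a separate C–C coupling, all with two ionisable electron-rich benzylic carbinols present.
- Comparison: the chosen plan sets against this a substrate whose two C3 arms differ from the outset, no statistical step, and catalytic creation of C5 and C7.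

Alternative 2: The ring is grown out of a furan; the cut runs through O1–C6 and stores C3–C6 as the four furan carbons. Carbinol A3 is oxidised at a carbon anode in methanol with bromide as mediator. On treatment with aqueous acid the oxidised furan ring opens and the carbinol oxygen closes onto the former furan C5, giving pyranone A4.
- Merits: ring, O1–C6 and all core carbons are in place after one reagent-light, scalable step, and C2 comes from a simple enantioselective ketone reduction. In certainty of ring formation and cost per gram this road is ahead.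
- Weak points: A4 has the wrong oxidation level at four carbons. The C6 lactol must be deoxygenated with a silane and a Lewis acid, which also ionises the benzylic C2–O bond and would let the C2 aryl group settle equatorial. The C3 ketone must become a CH bearing the cinnamyl group, and the C4=C5 alkene and C7 ketone must be reduced. C3, C5 and C7 would all rest on substrate control, with the exocyclic C7 poorly controlled. The anode also meets two easily oxidised silyloxyarenes and an acyl-deactivated furan.
- Comparison: the chosen plan is longer before the ring exists, but it fixes every stereocentre on the open chain by reagent or catalyst and never exposes the finished C2 centre to acid.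

Alternative 3: The cut is at C3–C4, made as a double bond. In diene A5, O1 already links C2 and C6. The second-generation Grubbs catalyst RuCl2(=CHPh)(PCy3)(H2IMes) joins the methylidene carbon on C3 to the vinyl group on C5, and the same ruthenium under hydrogen saturates the new alkene to give the all-cis oxane A6.
- Merits: ring-closing metathesis to a six-membered ring is dependable, and hydrogen should add opposite to the cis-related C2 and C5 substituents, which is the all-cis result. For ring closure and for C3 this road is at least as safe as the Williamson closure chosen here.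
- Weak points: A5 must already contain C2, C5 and C7, so the hard pair C5/C7 is moved earlier rather than solved. The O1 ether between a hindered benzylic carbinol and a branched primary carbon must be made intermolecularly. The alkene to be hydrogenated is allylic to the benzylic C2–O bond, inviting isomerisation or hydrogenolysis. Because hydrogen is used, the cinnamyl alkene cannot be present, so the side chain is a silyloxyethyl stub that later costs desilylation, oxidation and an E-selective olefination.
- Comparison: the chosen plan spends one cross-metathesis on an allyl group, and accepts the risk of a new catalytic step in exchange for making C5, C6 and C7 in one operation.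

Key step: step 9

Assumption: the sense of induction of the confined acid on an internal styrene cannot be derived from the terminal-styrene case. Both antipodes of the catalyst are therefore to be tried on 15 and the one giving the (4R,5R)-dioxane used; the catalyst is written without configuration for that reason.

## Route

Step 1
Reactants: 1 (4R)-4-benzyl-1,3-oxazolidin-2-one; 2 pent-4-enoyl chloride
Product: 3 (4R)-4-benzyl-3-(pent-4-enoyl)-1,3-oxazolidin-2-one
Conditions: Et3N, DMAP (cat.), CH2Cl2, 0 °C → rt
Reagents that add atoms: none
Why: N-acylation of the oxazolidinone by the acid chloride under nucleophilic catalysis; the stereocentre of the auxiliary is not involved.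

Step 2
Reactants: 3 pentenoyl imide; 4 4-[(tert-butyldimethylsilyl)oxy]benzaldehyde
Product: 6 syn-aldol adduct (4R)-4-benzyl-3-[(2R)-2-[(R)-(4-TBSO-phenyl)(hydroxy)methyl]pent-4-enoyl]-1,3-oxazolidin-2-one, via dibutylboron Z-enolate 5 (not isolated)
Conditions: Bu2BOTf, i-Pr2NEt, CH2Cl2, −78 → 0 °C; then 4, −78 → 0 °C; pH 7 buffer, MeOH, H2O2, 0 °C
Reagents that add atoms: none
Why: Evans syn-aldol reaction: the Z boron enolate reacts through a closed chair transition state with the auxiliary carbonyl turned away, and the aldehyde approaches the face opposite the benzyl group, which sets C2 and C3 together (syn, R,R with the R auxiliary); the aryl silyl ether withstands the peroxide work-up.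

Step 3
Reactants: 6 syn-aldol adduct
Product: 7 bis-silyl imide (4R)-4-benzyl-3-[(2R)-2-[(R)-(TBSO)(4-TBSO-phenyl)methyl]pent-4-enoyl]-1,3-oxazolidin-2-one
Conditions: TBSOTf, 2,6-lutidine, CH2Cl2, −78 → 0 °C
Reagents that add atoms: tert-butyldimethylsilyl triflate, CC(C)(C)[Si](C)(C)OS(=O)(=O)C(F)(F)F
Why: Silylation of the hindered benzylic aldol hydroxyl with a silyl triflate and a hindered base; it blocks retro-aldol cleavage and keeps O2 inert up to step 13.

Step 4
Reactants: 7 bis-silyl imide
Product: 8 (2S)-2-[(R)-(TBSO)(4-TBSO-phenyl)methyl]pent-4-en-1-ol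
Conditions: LiBH4, MeOH (1 equiv), Et2O, 0 °C
Reagents that add atoms: none
Why: Reductive cleavage of the N-acyl oxazolidinone: hydride attacks the exocyclic imide carbonyl, the auxiliary 1 is released for recovery and both silyl ethers are untouched; C3 is not epimerisable under these conditions.

Step 5
Reactants: 8 primary alcohol
Product: 9 tert-butyl{4-[(1R,2R)-1-(TBSO)-2-(iodomethyl)pent-4-en-1-yl]phenoxy}dimethylsilane
Conditions: I2, PPh3, imidazole, CH2Cl2, 0 °C → rt
Reagents that add atoms: iodine, II
Why: Appel-type iodination through the alkoxyphosphonium salt of the only free hydroxyl; substitution occurs at the primary carbon, so neither stereocentre is touched.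

Step 6
Reactants: 10 4-formylphenyl acetate (4-acetoxybenzaldehyde)
Product: 11 4-[(E)-2-iodoethenyl]phenyl acetate
Conditions: CHI3, CrCl2, THF, 0 °C → rt
Reagents that add atoms: iodoform, IC(I)I
Why: Takai olefination: the geminal dichromium species from iodoform adds to the aldehyde and eliminates to the E vinyl iodide; CrCl2 tolerates the aryl acetate.

Step 7
Reactants: 9 primary iodide; 11 (E)-vinyl iodide
Product: 13 4-[(1E,4S)-4-[(R)-(TBSO)(4-TBSO-phenyl)methyl]hepta-1,6-dien-1-yl]phenyl acetate, via alkylzinc iodide 12 (not isolated)
Conditions: Zn dust (activated with TMSCl/BrCH2CH2Br), LiCl, THF, 30 °C; then 11, Pd(OAc)2 (2 mol%), SPhos (4 mol%), THF, rt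
Reagents that add atoms: none
Why: Negishi coupling: zinc inserts into the primary C–I bond (no β-leaving group; silyl ethers and the ester of 11 are tolerated) and palladium joins C4 to C5 with retention of the E geometry of 11.

Step 8
Reactants: 13 coupled diene
Product: 15 4-[(1E,4S)-4-[(R)-(4-acetoxyphenyl)(TBSO)methyl]hepta-1,6-dien-1-yl]phenyl acetate, via phenol 14 (not isolated)
Conditions: Bu4NF (1.1 equiv), THF, 0 °C, short; then Ac2O, Et3N, DMAP (cat.), 0 °C → rt
Reagents that add atoms: acetic anhydride, CC(=O)OC(C)=O
Why: Fluoride cleaves the aryl silyl ether far faster than the hindered secondary alkyl silyl ether, and the phenoxide is acetylated in the same flask (any acetate lost from the other ring is restored); the acetoxy group makes the benzylic C2–O bond much harder to ionise in step 9.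

Step 9
Reactants: 15 (E)-styrene diacetate; 16 paraformaldehyde (formaldehyde source; one formaldehyde unit counted here)
Product: 17 4-[(4R,5R)-5-{(2S)-2-[(R)-(4-acetoxyphenyl)(TBSO)methyl]pent-4-en-1-yl}-1,3-dioxan-4-yl]phenyl acetate
Conditions: (HCHO)n (5 equiv), confined chiral imino-imidodiphosphoric acid (iIDP type, 5 mol%), cyclohexane/CHCl3, 20 °C
Reagents that add atoms: formaldehyde (the second of the two units taken up, from the same paraformaldehyde), C=O
Why: Proposed new method: a catalytic asymmetric intermolecular Prins reaction is known for terminal styrenes with paraformaldehyde under confined imino-imidodiphosphate acids, and the acid-mediated Prins reaction of (E)-1-arylpropenes to trans-4-aryl-5-alkyl-1,3-dioxanes is classical, but the enantio- and diastereoselective version on an internal, functionalised styrene has not been shown. The acid turns a formaldehyde oligomer into a hydroxymethyl-oxocarbenium ion pair held in the chiral pocket, so that two formaldehyde units enter 17, one as C6 and one as the acetal carbon; C5 of the styrene attacks the electrophilic carbon (the later C6) and the charge developing at benzylic C7 is taken up by the hemiacetal oxygen in a concerted, asynchronous [4+2]-type addition. The 1,3-dioxane thus closes by C7–O bond formation through a six-membered chair in which both former alkene carbons become ring atoms (endo with respect to the old double bond, suprafacial), so the E geometry becomes the 4,5-trans diequatorial relation, which is also the thermodynamic one should the ion pair live longer. C5 is set by the alkene face that the catalyst exposes (catalyst control over the C3 centre, matched antipode of the acid to be chosen), and C7 follows from C5 through the syn addition. Regiochemistry rests on benzylic stabilisation at C7, and chemoselectivity over the allyl group on the much lower nucleophilicity of an isolated terminal alkene. The acetoxy groups hold both arenes near the electronic level of styrene, which suppresses cationic oligomerisation and ionisation at C2 and C7, and the silyl ether on O2 prevents a competing oxocarbenium cyclisation of a free C2 hydroxyl onto the styrene; should the internal alkene prove sluggish, the more acidic imidodiphosphorimidate (IDPi) congeners are the stronger catalysts of the same family.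

Step 10
Reactants: 17 trans-dioxane
Product: 19 4-[(1R,2R)-2-{(2S)-2-[(R)-(4-acetoxyphenyl)(TBSO)methyl]pent-4-en-1-yl}-1,3-dihydroxypropyl]phenyl acetate, via alkoxymethyl-bipyridinium triflate 18 (not isolated)
Conditions: TMSOTf, 2,2′-bipyridyl, CH2Cl2, 0 °C → rt; then H2O
Reagents that add atoms: none
Why: Known mild cleavage of methylene acetals: the silyl triflate opens the formal at the less hindered O6 and bipyridyl traps the oxocarbenium ion as an N-(alkoxymethyl)pyridinium salt, which water hydrolyses to the C7 hydroxyl and formaldehyde while the trimethylsilyl ether on O6 falls off; no free strong acid is present, so the benzylic C–O bonds, the TBS ether and the acetates should persist.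

Step 11
Reactants: 19 allyl diol; 20 4-ethenylphenyl acetate (4-acetoxystyrene)
Product: 21 4-[(1E,4S,6R,7R)-7-(4-acetoxyphenyl)-4-[(R)-(4-acetoxyphenyl)(TBSO)methyl]-7-hydroxy-6-(hydroxymethyl)hept-1-en-1-yl]phenyl acetate
Conditions: second-generation Grubbs catalyst RuCl2(=CHPh)(PCy3)(H2IMes) (5 mol%), 20 (4 equiv), CH2Cl2, 40 °C
Reagents that add atoms: none
Why: Olefin cross-metathesis of a terminal alkene with a styrene: loss of ethylene drives the reaction, the conjugated E alkene is favoured, and free hydroxyls, esters and the silyl ether are tolerated; no other alkene is left in 19 after step 9.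

Step 12
Reactants: 21 diol
Product: 22 (2R,4S,6E)-2-[(R)-(4-acetoxyphenyl)(hydroxy)methyl]-4-[(R)-(4-acetoxyphenyl)(TBSO)methyl]-7-(4-acetoxyphenyl)hept-6-en-1-yl 4-methylbenzenesulfonate
Conditions: TsCl (1.2 equiv), Et3N, DMAP (cat.), CH2Cl2, 0 °C
Reagents that add atoms: 4-toluenesulfonyl chloride, Cc1ccc(cc1)S(Cl)(=O)=O
Why: Selective sulfonylation of the primary C6 hydroxyl beside the hindered secondary benzylic C7 hydroxyl; this turns C6 into the electrophile for ring closure.

Step 13
Reactants: 22 silyl ether tosylate
Product: 23 (2R,4S,6E)-2,4-bis[(R)-(4-acetoxyphenyl)(hydroxy)methyl]-7-(4-acetoxyphenyl)hept-6-en-1-yl 4-methylbenzenesulfonate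
Conditions: HF·pyridine, pyridine, THF, 0 °C → rt
Reagents that add atoms: none
Why: Buffered, non-basic desilylation frees the C2 hydroxyl while the phenols are still acetates and the tosylate is intact, so O2 is never an ester or silyl ether when a phenoxide is later generated.

Step 14
Reactants: 23 hydroxy tosylate triacetate
Product: 25 4-[(2R,3S,5R)-5-[(R)-hydroxy(4-hydroxyphenyl)methyl]-3-[(2E)-3-(4-hydroxyphenyl)prop-2-en-1-yl]oxan-2-yl]phenol, via triphenol tosylate 24 (not isolated)
Conditions: NaOMe (8 equiv), MeOH/THF, 0 °C → rt; then NH4Cl (aq)
Reagents that add atoms: none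
Why: Methoxide removes the three aryl acetates as methyl acetate, and the C2 alkoxide closes O1–C6 by an intramolecular Williamson 6-exo-tet SN2 displacement at the primary carbon, which keeps the C2 configuration because its C–O bond is not broken and should be far faster than 4-exo closure from O7; no benzylic oxygen carries a leaving group when the phenoxides form, and the near-neutral quench avoids acid at the axial-aryl C2 centre.

## Compound list

1 | (4R)-4-benzyl-1,3-oxazolidin-2-one | O=C1N[C@H](Cc2ccccc2)CO1 | starting material
2 | pent-4-enoyl chloride | C=CCCC(=O)Cl | starting material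
3 | (4R)-4-benzyl-3-(pent-4-enoyl)-1,3-oxazolidin-2-one | C=CCCC(=O)N1[C@H](Cc2ccccc2)COC1=O | intermediate
4 | 4-[(tert-butyldimethylsilyl)oxy]benzaldehyde | CC(C)(C)[Si](C)(C)Oc1ccc(C=O)cc1 | starting material
5 | (4R)-4-benzyl-3-{(1Z)-1-[(dibutylboranyl)oxy]penta-1,4-dien-1-yl}-1,3-oxazolidin-2-one (boron Z-enolate of 3) | C=CC/C=C(\OB(CCCC)CCCC)N1[C@H](Cc2ccccc2)COC1=O | intermediate
6 | (4R)-4-benzyl-3-[(2R)-2-[(R)-{4-[(tert-butyldimethylsilyl)oxy]phenyl}(hydroxy)methyl]pent-4-enoyl]-1,3-oxazolidin-2-one | C=CC[C@@H](C(=O)N1[C@H](Cc2ccccc2)COC1=O)[C@@H](O)c1ccc(O[Si](C)(C)C(C)(C)C)cc1 | intermediate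
7 | (4R)-4-benzyl-3-[(2R)-2-[(R)-[(tert-butyldimethylsilyl)oxy]{4-[(tert-butyldimethylsilyl)oxy]phenyl}methyl]pent-4-enoyl]-1,3-oxazolidin-2-one | C=CC[C@@H](C(=O)N1[C@H](Cc2ccccc2)COC1=O)[C@@H](O[Si](C)(C)C(C)(C)C)c1ccc(O[Si](C)(C)C(C)(C)C)cc1 | intermediate
8 | (2S)-2-[(R)-[(tert-butyldimethylsilyl)oxy]{4-[(tert-butyldimethylsilyl)oxy]phenyl}methyl]pent-4-en-1-ol | C=CC[C@@H](CO)[C@@H](O[Si](C)(C)C(C)(C)C)c1ccc(O[Si](C)(C)C(C)(C)C)cc1 | intermediate
9 | tert-butyl{4-[(1R,2R)-1-[(tert-butyldimethylsilyl)oxy]-2-(iodomethyl)pent-4-en-1-yl]phenoxy}dimethylsilane | C=CC[C@@H](CI)[C@@H](O[Si](C)(C)C(C)(C)C)c1ccc(O[Si](C)(C)C(C)(C)C)cc1 | intermediate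
10 | 4-formylphenyl acetate (4-acetoxybenzaldehyde) | CC(=O)Oc1ccc(C=O)cc1 | starting material
11 | 4-[(E)-2-iodoethenyl]phenyl acetate | CC(=O)Oc1ccc(/C=C/I)cc1 | intermediate
12 | {(2R)-2-[(R)-[(tert-butyldimethylsilyl)oxy]{4-[(tert-butyldimethylsilyl)oxy]phenyl}methyl]pent-4-en-1-yl}zinc iodide | C=CC[C@@H](C[Zn]I)[C@@H](O[Si](C)(C)C(C)(C)C)c1ccc(O[Si](C)(C)C(C)(C)C)cc1 | intermediate
13 | 4-[(1E,4S)-4-[(R)-[(tert-butyldimethylsilyl)oxy]{4-[(tert-butyldimethylsilyl)oxy]phenyl}methyl]hepta-1,6-dien-1-yl]phenyl acetate | C=CC[C@@H](C/C=C/c1ccc(OC(C)=O)cc1)[C@@H](O[Si](C)(C)C(C)(C)C)c1ccc(O[Si](C)(C)C(C)(C)C)cc1 | intermediate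
14 | 4-[(1E,4S)-4-[(R)-[(tert-butyldimethylsilyl)oxy](4-hydroxyphenyl)methyl]hepta-1,6-dien-1-yl]phenyl acetate | C=CC[C@@H](C/C=C/c1ccc(OC(C)=O)cc1)[C@@H](O[Si](C)(C)C(C)(C)C)c1ccc(O)cc1 | intermediate
15 | 4-[(1E,4S)-4-[(R)-[4-(acetyloxy)phenyl][(tert-butyldimethylsilyl)oxy]methyl]hepta-1,6-dien-1-yl]phenyl acetate | C=CC[C@@H](C/C=C/c1ccc(OC(C)=O)cc1)[C@@H](O[Si](C)(C)C(C)(C)C)c1ccc(OC(C)=O)cc1 | intermediate
16 | paraformaldehyde (formaldehyde source) | C=O | starting material
17 | 4-[(4R,5R)-5-{(2S)-2-[(R)-[4-(acetyloxy)phenyl][(tert-butyldimethylsilyl)oxy]methyl]pent-4-en-1-yl}-1,3-dioxan-4-yl]phenyl acetate | C=CC[C@@H](C[C@H]1[C@@H](OCOC1)c1ccc(OC(C)=O)cc1)[C@@H](O[Si](C)(C)C(C)(C)C)c1ccc(OC(C)=O)cc1 | intermediate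
18 | N-(alkoxymethyl)-2,2′-bipyridinium triflate from 17: O7 bound to CH2–N(+) of bipyridyl, O6 as trimethylsilyl ether, all stereocentres as in 17 | C=CC[C@@H](C[C@H](CO[Si](C)(C)C)[C@@H](OC[n+]1ccccc1-c1ccccn1)c1ccc(OC(C)=O)cc1)[C@@H](O[Si](C)(C)C(C)(C)C)c1ccc(OC(C)=O)cc1.[O-]S(=O)(=O)C(F)(F)F | intermediate
19 | 4-[(1R,2R)-2-{(2S)-2-[(R)-[4-(acetyloxy)phenyl][(tert-butyldimethylsilyl)oxy]methyl]pent-4-en-1-yl}-1,3-dihydroxypropyl]phenyl acetate | C=CC[C@@H](C[C@H](CO)[C@@H](O)c1ccc(OC(C)=O)cc1)[C@@H](O[Si](C)(C)C(C)(C)C)c1ccc(OC(C)=O)cc1 | intermediate
20 | 4-ethenylphenyl acetate (4-acetoxystyrene) | C=Cc1ccc(OC(C)=O)cc1 | starting material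
21 | 4-[(1E,4S,6R,7R)-7-[4-(acetyloxy)phenyl]-4-[(R)-[4-(acetyloxy)phenyl][(tert-butyldimethylsilyl)oxy]methyl]-7-hydroxy-6-(hydroxymethyl)hept-1-en-1-yl]phenyl acetate | CC(=O)Oc1ccc(/C=C/C[C@@H](C[C@H](CO)[C@@H](O)c2ccc(OC(C)=O)cc2)[C@@H](O[Si](C)(C)C(C)(C)C)c2ccc(OC(C)=O)cc2)cc1 | intermediate
22 | (2R,4S,6E)-2-[(R)-[4-(acetyloxy)phenyl](hydroxy)methyl]-4-[(R)-[4-(acetyloxy)phenyl][(tert-butyldimethylsilyl)oxy]methyl]-7-[4-(acetyloxy)phenyl]hept-6-en-1-yl 4-methylbenzenesulfonate | CC(=O)Oc1ccc(/C=C/C[C@@H](C[C@H](COS(=O)(=O)c2ccc(C)cc2)[C@@H](O)c2ccc(OC(C)=O)cc2)[C@@H](O[Si](C)(C)C(C)(C)C)c2ccc(OC(C)=O)cc2)cc1 | intermediate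
23 | (2R,4S,6E)-2,4-bis[(R)-[4-(acetyloxy)phenyl](hydroxy)methyl]-7-[4-(acetyloxy)phenyl]hept-6-en-1-yl 4-methylbenzenesulfonate | CC(=O)Oc1ccc(/C=C/C[C@@H](C[C@H](COS(=O)(=O)c2ccc(C)cc2)[C@@H](O)c2ccc(OC(C)=O)cc2)[C@@H](O)c2ccc(OC(C)=O)cc2)cc1 | intermediate
24 | (2R,4S,6E)-2,4-bis[(R)-hydroxy(4-hydroxyphenyl)methyl]-7-(4-hydroxyphenyl)hept-6-en-1-yl 4-methylbenzenesulfonate | Oc1ccc(/C=C/C[C@@H](C[C@H](COS(=O)(=O)c2ccc(C)cc2)[C@@H](O)c2ccc(O)cc2)[C@@H](O)c2ccc(O)cc2)cc1 | intermediate
25 | 4-[(2R,3S,5R)-5-[(R)-hydroxy(4-hydroxyphenyl)methyl]-3-[(2E)-3-(4-hydroxyphenyl)prop-2-en-1-yl]oxan-2-yl]phenol (CNP0182155.1) | Oc1ccc(/C=C/C[C@H]2C[C@@H]([C@@H](O)c3ccc(O)cc3)CO[C@H]2c2ccc(O)cc2)cc1 | target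

## Step count and uncertain steps

Total step count: 14. Longest linear sequence: 13 steps (steps 1–5 and 7–14, from 1 and 2); step 6 is a one-step branch from 10.

**Step 9 (key step; carries the label for a new method).**
- Most likely failure: slow conversion or poor facial selectivity. A 1,2-disubstituted alkene with a branched chain must enter a pocket developed for monosubstituted styrenes, and the catalyst has to override whatever bias the C3 centre exerts. A second concern is loss of the silyl ether under prolonged acid, which would open an oxocarbenium cyclisation from O2.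
- Fallback (known reactions only): C5 and C7 are made by an amine-catalysed anti-aldol reaction instead. The detour sets out from iodide 9. Alkylation of lithiated acetaldehyde N,N-dimethylhydrazone (LiN(i-Pr)2, THF, −78 °C → rt) with 9 gives the bis-silylated hept-6-enal dimethylhydrazone F1. Fluoride followed by acetic anhydride, as in step 8, exchanges the aryl silyl ether for the acetate and gives the acetoxy hydrazone F2. CuCl2 in buffered aqueous THF releases the aldehyde F3. (S)-Proline in DMF adds F3, through its enamine, to an excess of aldehyde 10 and gives the anti β-hydroxy aldehyde F4 with C5 and C7 as in the target. NaBH4 at low temperature reduces F4 in the same flask to diol 19, where the route is rejoined before step 11.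
- Price of the fallback: five operations instead of two, and only moderate anti preference with aromatic acceptors, so the syn isomer would have to be removed at the stage of 19.

**Step 10.**
- Most likely failure: incomplete opening of the formal, the most robust of the acetals. If it is forced with more silyl triflate, the TBS ether may be lost or the benzylic C7–O bond may ionise.
- Fallback: a gentler class of reagent for a formaldehyde acetal is not at hand, so the alternative is to avoid the acetal. The aldol detour described for step 9 sets out from iodide 9 and reaches diol 19 without a formal; it makes no compound beyond those named there.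

**Step 14.**
- Most likely failure: ring closure that is slow relative to other pathways. These are displacement of the tosylate by methoxide, fragmentation or four-membered ring closure from the C7 alkoxide, and, on long exposure, base-induced opening of the benzylic C2–O1 bond through a quinone methide with epimerisation to the equatorial aryl isomer.
- Fallback: ring closure without base, before the phenols are freed. It sets out from diol 21. HF·pyridine removes the silyl ether and gives the triol triacetate F5. Tf2O and 2,6-lutidine in CH2Cl2 at −78 °C sulfonylate the primary hydroxyl selectively, and the C2 hydroxyl displaces the triflate on warming (a cyclodehydration of known type for 1,5-diols), giving the oxane triacetate F6. K2CO3 in MeOH at 0 °C then removes the three acetates and returns the route at 25.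

**Step 7.**
- Most likely failure: sluggish zinc insertion into the β-branched iodide, or protonolysis of the alkylzinc before coupling, so that reduced material accumulates.
- Fallback: B-alkyl Suzuki–Miyaura coupling. From iodide 9, iodine–lithium exchange (t-BuLi, Et2O, −78 °C) and capture with 9-methoxy-9-borabicyclo[3.3.1]nonane give the lithium alkyl(methoxy)borate F7. F7 is coupled with vinyl iodide 11 under PdCl2(dppf) and aqueous K3PO4 in DMF at rt to give 13, where the route continues; should part of the aryl acetate be lost to the base, the acetylation of step 8 restores it.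

## Further compounds

F1 | step 9 | N,N-dimethylhydrazone of (4R)-4-[(R)-[(tert-butyldimethylsilyl)oxy]{4-[(tert-butyldimethylsilyl)oxy]phenyl}methyl]hept-6-enal | C=CC[C@@H](CCC=NN(C)C)[C@@H](O[Si](C)(C)C(C)(C)C)c1ccc(O[Si](C)(C)C(C)(C)C)cc1
F2 | step 9 | N,N-dimethylhydrazone of (4R)-4-[(R)-[4-(acetyloxy)phenyl][(tert-butyldimethylsilyl)oxy]methyl]hept-6-enal | C=CC[C@@H](CCC=NN(C)C)[C@@H](O[Si](C)(C)C(C)(C)C)c1ccc(OC(C)=O)cc1
F3 | step 9 | 4-[(1R,2R)-1-[(tert-butyldimethylsilyl)oxy]-2-(3-oxopropyl)pent-4-en-1-yl]phenyl acetate | C=CC[C@@H](CCC=O)[C@@H](O[Si](C)(C)C(C)(C)C)c1ccc(OC(C)=O)cc1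
F4 | step 9 | (2S,3R)-3-[4-(acetyloxy)phenyl]-2-{(2S)-2-[(R)-[4-(acetyloxy)phenyl][(tert-butyldimethylsilyl)oxy]methyl]pent-4-en-1-yl}-3-hydroxypropanal | C=CC[C@@H](C[C@H](C=O)[C@@H](O)c1ccc(OC(C)=O)cc1)[C@@H](O[Si](C)(C)C(C)(C)C)c1ccc(OC(C)=O)cc1
F0 | step 10 | none | none
F5 | step 14 | 4-[(1E,4S,6R,7R)-7-[4-(acetyloxy)phenyl]-4-[(R)-[4-(acetyloxy)phenyl](hydroxy)methyl]-7-hydroxy-6-(hydroxymethyl)hept-1-en-1-yl]phenyl acetate | CC(=O)Oc1ccc(/C=C/C[C@@H](C[C@H](CO)[C@@H](O)c2ccc(OC(C)=O)cc2)[C@@H](O)c2ccc(OC(C)=O)cc2)cc1
F6 | step 14 | 4-[(2R,3S,5R)-5-[(R)-[4-(acetyloxy)phenyl](hydroxy)methyl]-3-{(2E)-3-[4-(acetyloxy)phenyl]prop-2-en-1-yl}oxan-2-yl]phenyl acetate | CC(=O)Oc1ccc(/C=C/C[C@H]2C[C@@H]([C@@H](O)c3ccc(OC(C)=O)cc3)CO[C@H]2c2ccc(OC(C)=O)cc2)cc1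
F7 | step 7 | lithium 9-methoxy-9-{(2R)-2-[(R)-[(tert-butyldimethylsilyl)oxy]{4-[(tert-butyldimethylsilyl)oxy]phenyl}methyl]pent-4-en-1-yl}-9-boranuidabicyclo[3.3.1]nonane | [Li+].C=CC[C@@H](C[B-]1(OC)C2CCCC1CCC2)[C@@H](O[Si](C)(C)C(C)(C)C)c1ccc(O[Si](C)(C)C(C)(C)C)cc1
A1 | alternative 1 | glutaryl bis-imide, 1,5-bis[(4R)-4-benzyl-2-oxo-1,3-oxazolidin-3-yl]pentane-1,5-dione | O=C(CCCC(=O)N1[C@H](Cc2ccccc2)COC1=O)N1[C@H](Cc2ccccc2)COC1=O
A2 | alternative 1 | twofold-symmetric bis(anti-aldol) diol from A1 and two molecules of 4 | CC(C)(C)[Si](C)(C)Oc1ccc(cc1)[C@H](O)[C@@H](C(=O)N1[C@H](Cc2ccccc2)COC1=O)C[C@H](C(=O)N1[C@H](Cc2ccccc2)COC1=O)[C@@H](O)c1ccc(O[Si](C)(C)C(C)(C)C)cc1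
A3 | alternative 2 | (S)-{4-[(tert-butyldimethylsilyl)oxy]phenyl}(4-{4-[(tert-butyldimethylsilyl)oxy]benzoyl}furan-2-yl)methanol | O[C@H](c1cc(co1)C(=O)c1ccc(O[Si](C)(C)C(C)(C)C)cc1)c1ccc(O[Si](C)(C)C(C)(C)C)cc1
A4 | alternative 2 | (2S)-2-aryl-5-aroyl-6-hydroxy-2H-pyran-3(6H)-one, aryl = 4-[(tert-butyldimethylsilyl)oxy]phenyl (C6 anomers) | O=C1C=C(C(=O)c2ccc(O[Si](C)(C)C(C)(C)C)cc2)C(O)O[C@H]1c1ccc(O[Si](C)(C)C(C)(C)C)cc1
A5 | alternative 3 | metathesis diene: ether of O1 between C2 (aryl, 1-methylidene-3-silyloxypropyl) and C6 of the 2-vinyl C5–C7 fragment, all oxygens as TBS ethers | C=C[C@@H]([C@@H](O[Si](C)(C)C(C)(C)C)c1ccc(O[Si](C)(C)C(C)(C)C)cc1)CO[C@H](C(=C)CCO[Si](C)(C)C(C)(C)C)c1ccc(O[Si](C)(C)C(C)(C)C)cc1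
A6 | alternative 3 | all-cis 2,3,5-trisubstituted oxane with 2-silyloxyethyl chain on C3 | CC(C)(C)[Si](C)(C)OCC[C@H]2C[C@@H]([C@@H](O[Si](C)(C)C(C)(C)C)c3ccc(O[Si](C)(C)C(C)(C)C)cc3)CO[C@H]2c2ccc(O[Si](C)(C)C(C)(C)C)cc2
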